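**Retrosynthetic overview**

- Feature: ring C has OH on C2 and C4, H on C3 and C6, the methine C* on C1 and the ketone arm on C5. It is the dienol tautomer of a cyclohex-4-ene-1,3-dione, so its C1=C6 bond can be made as a plain alkene by ring-closing metathesis. Ring C is the only ring formed (rings A, B and D are bought).
- Target ⇐ hydrogenolysis of three benzyl ethers and ketal hydrolysis ⇐ ring C resorcinol ⇐ metathesis and aromatisation of an acyclic 2-methylidene-6-vinyl 1,3-dione (C1=C6 formed, ethylene lost).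
- Dione ⇐ aldol addition then oxidation (C3–C4 bond) between a methyl enone carrying C* (left half) and a racemic α-vinyl aldehyde carrying the ketal-masked ring D ketone (right half).
- Left half: C* from rhodium/BINAP conjugate addition of the ring B boronic acid to a ring A pentenoate (Negishi coupling, cross-metathesis); then partial reduction, α-methylenation, methyl addition, oxidation.
- Right half: ring D chloroketone → benzyl ether → dioxolane → iodide; deconjugative α-alkylation of ethyl crotonate; partial reduction.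

Key step: step 16

Assumption: the facial sense of the rhodium/BINAP arylation is taken from the usual α-face model for (E)-enoates, on which the (R)-ligand is specified; the antipodal ligand would be used if the configuration of 8 proved opposite.

**Route**

Step 1
Reactants: 1 4-bromo-3-methoxyphenol
Product: 2 4-(benzyloxy)-1-bromo-2-methoxybenzene
Conditions: BnBr, K2CO3, DMF, rt
Reagents that add atoms: benzyl bromide, BrCc1ccccc1
Why: Williamson O-alkylation of the phenoxide with a benzylic bromide is dependable and leaves the aryl bromide untouched.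

Step 2
Reactants: 2 4-(benzyloxy)-1-bromo-2-methoxybenzene; 3 but-3-en-1-ylzinc bromide
Product: 4 4-(benzyloxy)-1-(but-3-en-1-yl)-2-methoxybenzene
Conditions: Pd(OAc)2 (2 mol%), SPhos (4 mol%), THF, 50 °C
Reagents that add atoms: none
Why: Negishi coupling, in which oxidative addition of the aryl bromide to zerovalent palladium carrying the bulky biarylphosphine, transmetalation from the primary alkylzinc and fast reductive elimination should form the aryl–CH2 bond without β-hydride loss.

Step 3
Reactants: 4 4-(benzyloxy)-1-(but-3-en-1-yl)-2-methoxybenzene; 5 ethyl acrylate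
Product: 6 ethyl (E)-5-[4-(benzyloxy)-2-methoxyphenyl]pent-2-enoate
Conditions: second-generation Grubbs catalyst RuCl2(=CHPh)(PCy3)(SIMes) (3 mol%), 5 (3 equiv), CH2Cl2, 40 °C
Reagents that add atoms: none
Why: Olefin cross-metathesis of a terminal alkene with an acrylate, which homodimerises slowly, should give the (E)-enoate selectively.

Step 4
Reactants: 6 ethyl (E)-5-[4-(benzyloxy)-2-methoxyphenyl]pent-2-enoate; 7 4-(benzyloxy)phenylboronic acid
Product: 8 ethyl (S)-5-[4-(benzyloxy)-2-methoxyphenyl]-3-[4-(benzyloxy)phenyl]pentanoate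
Conditions: Rh(acac)(C2H4)2 (3 mol%), (R)-BINAP (3.3 mol%), 7 (3 equiv), dioxane/H2O 10:1, 100 °C
Reagents that add atoms: none
Why: Hayashi–Miyaura asymmetric 1,4-addition, in which the aryl-rhodium/(R)-BINAP species should insert the (E)-enoate on its C2-re face and so place ring B to give the (S) centre C* (the same spatial arrangement becomes (R) in the target by change of CIP priorities only).

Step 5
Reactants: 8 ethyl (S)-5-[4-(benzyloxy)-2-methoxyphenyl]-3-[4-(benzyloxy)phenyl]pentanoate
Product: 9 (S)-5-[4-(benzyloxy)-2-methoxyphenyl]-3-[4-(benzyloxy)phenyl]pentanal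
Conditions: i-Bu2AlH (1.1 equiv), CH2Cl2, −78 °C; MeOH, then aq. potassium sodium tartrate (KNaC4H4O6)
Reagents that add atoms: none
Why: Partial hydride reduction of the ester stops at the aluminium hemiacetal at low temperature and releases the aldehyde on work-up, and the β-stereocentre cannot epimerise.

Step 6
Reactants: 9 (S)-5-[4-(benzyloxy)-2-methoxyphenyl]-3-[4-(benzyloxy)phenyl]pentanal
Product: 10 2-{(1R)-3-[4-(benzyloxy)-2-methoxyphenyl]-1-[4-(benzyloxy)phenyl]propyl}prop-2-enal
Conditions: 37% aq. CH2O, pyrrolidine (10 mol%), EtCO2H (10 mol%), i-PrOH, 45 °C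
Reagents that add atoms: formaldehyde, C=O
Why: Amine-catalysed α-methylenation (Mannich condensation through the enamine, then loss of the amine) acts only on the α-CH2, and C*–H, which ends up on the α-substituent of the enal, is not acidified.

Step 7
Reactants: 10 2-{(1R)-3-[4-(benzyloxy)-2-methoxyphenyl]-1-[4-(benzyloxy)phenyl]propyl}prop-2-enal
Product: 11 3-{(1R)-3-[4-(benzyloxy)-2-methoxyphenyl]-1-[4-(benzyloxy)phenyl]propyl}but-3-en-2-ol (both carbinol epimers)
Conditions: MeMgBr, THF, −78 °C; aq. NH4Cl
Reagents that add atoms: methylmagnesium bromide, C[Mg]Br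
Why: Grignard 1,2-addition to the aldehyde is strongly favoured over conjugate addition, and the new carbinol centre is removed in the next step.

Step 8
Reactants: 11 3-{(1R)-3-[4-(benzyloxy)-2-methoxyphenyl]-1-[4-(benzyloxy)phenyl]propyl}but-3-en-2-ol
Product: 12 3-{(1R)-3-[4-(benzyloxy)-2-methoxyphenyl]-1-[4-(benzyloxy)phenyl]propyl}but-3-en-2-one
Conditions: Dess–Martin periodinane, pyridine, CH2Cl2, 0 °C to rt
Reagents that add atoms: none
Why: Dess–Martin oxidation of the secondary allylic alcohol gives the methyl enone under neutral conditions that leave the benzyl ethers and C* alone.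

Step 9
Reactants: 13 3-chloro-1-(4-hydroxyphenyl)propan-1-one
Product: 14 1-[4-(benzyloxy)phenyl]-3-chloropropan-1-one
Conditions: BnOH, PPh3, DIAD, THF, 0 °C to rt
Reagents that add atoms: benzyl alcohol, OCc1ccccc1
Why: Mitsunobu etherification benzylates the acidic phenol without a free base, which avoids loss of HCl from the β-chloro ketone.

Step 10
Reactants: 14 1-[4-(benzyloxy)phenyl]-3-chloropropan-1-one
Product: 15 2-[4-(benzyloxy)phenyl]-2-(2-chloroethyl)-1,3-dioxolane
Conditions: HOCH2CH2OH (10 equiv), p-TsOH·H2O (5 mol%), toluene, reflux, Dean–Stark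
Reagents that add atoms: ethylene glycol, OCCO
Why: Acid-catalysed ketalisation with azeotropic removal of water masks the aryl ketone, and acid does not eliminate the β-chloride.

Step 11
Reactants: 15 2-[4-(benzyloxy)phenyl]-2-(2-chloroethyl)-1,3-dioxolane
Product: 16 2-[4-(benzyloxy)phenyl]-2-(2-iodoethyl)-1,3-dioxolane
Conditions: NaI (4 equiv), acetone, reflux
Reagents that add atoms: sodium iodide, [Na+].[I-]
Why: Finkelstein halide exchange at the primary carbon is driven by precipitation of sodium chloride.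

Step 12
Reactants: 17 ethyl (E)-but-2-enoate (ethyl crotonate); 16 2-[4-(benzyloxy)phenyl]-2-(2-iodoethyl)-1,3-dioxolane
Product: 19 ethyl 2-{2-[2-(4-(benzyloxy)phenyl)-1,3-dioxolan-2-yl]ethyl}but-3-enoate (racemic), via lithium dienolate of ethyl crotonate 18 (not isolated)
Conditions: LiN(i-Pr)2 (1.5 equiv), HMPA, THF, −78 °C; then 16, −78 to −20 °C
Reagents that add atoms: none
Why: Deconjugative α-alkylation, in which γ-deprotonation of the crotonate gives the extended dienolate that reacts with the primary iodide at its α-carbon to leave the β,γ-unsaturated (vinyl) ester.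

Step 13
Reactants: 19 ethyl 2-{2-[2-(4-(benzyloxy)phenyl)-1,3-dioxolan-2-yl]ethyl}but-3-enoate
Product: 20 2-{2-[2-(4-(benzyloxy)phenyl)-1,3-dioxolan-2-yl]ethyl}but-3-enal (racemic)
Conditions: i-Bu2AlH (1.1 equiv), CH2Cl2, −78 °C; MeOH, then aq. potassium sodium tartrate (KNaC4H4O6); crude product used at once
Reagents that add atoms: none
Why: Partial hydride reduction of the α-branched ester should stop at the aldehyde at −78 °C, and immediate use limits migration of the double bond into conjugation.

Step 14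
Reactants: 12 3-{(1R)-3-[4-(benzyloxy)-2-methoxyphenyl]-1-[4-(benzyloxy)phenyl]propyl}but-3-en-2-one; 20 2-{2-[2-(4-(benzyloxy)phenyl)-1,3-dioxolan-2-yl]ethyl}but-3-enal
Product: 22 2-{(1R)-3-[4-(benzyloxy)-2-methoxyphenyl]-1-[4-(benzyloxy)phenyl]propyl}-6-{2-[2-(4-(benzyloxy)phenyl)-1,3-dioxolan-2-yl]ethyl}-5-hydroxyocta-1,7-dien-3-one (mixture at C5 and C6), via lithium enolate of enone 12 21 (not isolated)
Conditions: LiN(SiMe3)2 (1.05 equiv), THF, −78 °C; then 20 (1.2 equiv), −78 °C; AcOH in THF, −78 °C
Reagents that add atoms: none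
Why: Aldol addition of the kinetic lithium enolate, which can form only at the methyl group of 12, to the aldehyde at −78 °C should outrun proton transfer, and the two new centres are removed later.

Step 15
Reactants: 22 the aldol adduct (5-hydroxyocta-1,7-dien-3-one)
Product: 23 2-{(1R)-3-[4-(benzyloxy)-2-methoxyphenyl]-1-[4-(benzyloxy)phenyl]propyl}-6-{2-[2-(4-(benzyloxy)phenyl)-1,3-dioxolan-2-yl]ethyl}octa-1,7-diene-3,5-dione (C6 epimers, keto and enol forms)
Conditions: Dess–Martin periodinane (1.2 equiv), pyridine, CH2Cl2, 0 °C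
Reagents that add atoms: none
Why: Dess–Martin oxidation of a β-hydroxy ketone to the 1,3-diketone is standard and, being non-basic, should leave the α-vinyl group and the ketal in place.

Step 16
Reactants: 23 the octa-1,7-diene-3,5-dione
Product: 25 4-{(1R)-3-[4-(benzyloxy)-2-methoxyphenyl]-1-[4-(benzyloxy)phenyl]propyl}-6-{2-[2-(4-(benzyloxy)phenyl)-1,3-dioxolan-2-yl]ethyl}benzene-1,3-diol, via cyclohex-4-ene-1,3-dione 24 (not isolated)
Conditions: second-generation Hoveyda–Grubbs catalyst RuCl2(=CH-C6H4-2-O-i-Pr)(SIMes) (10 mol% in two portions), AcOH (20 mol%), toluene (0.005 M), 80 °C, argon sparge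
Reagents that add atoms: none
Why: Proposed new method: the ruthenium carbene should load on the monosubstituted vinyl group at C5, add across the 1,1-disubstituted enone alkene at C1 to a ruthenacyclobutane and cyclorevert to the C1=C6 bond with loss of ethylene, giving cyclohex-4-ene-1,3-dione 24, whose double enolisation delivers the resorcinol and erases the C5 centre. The closest known reaction type is ring-closing metathesis with tautomerisation of acyclic dienones and trienones to phenols, the new element being the 1,3-dione oxidation level that leads to a resorcinol. Ring C is closed as a six-membered carbocycle by ring-closing metathesis between two terminal alkenes, and it is the only ring formed. No stereocentre is created, and C* is a spectator because its C–H bond lies on the α-substituent of the enone, cross-conjugated to the carbonyl. The step needs closure onto a hindered, electron-poor 1,1-disubstituted alkene in preference to dimerisation through the vinyl group, which high dilution, the favoured ring size and the irreversible aromatisation should secure. Because the hydrogen-bonded enol of 23 holds C1 and C5 anti across the enol double bond, closure must pass through the diketo tautomer, so heat and a little acetic acid are used to keep the tautomers in exchange and to quench ruthenium hydrides that would move the vinyl double bond into conjugation.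

Step 17
Reactants: 25 the ring C resorcinol with the ketal arm
Product: 26 1-[4-(benzyloxy)phenyl]-3-(5-{(1R)-3-[4-(benzyloxy)-2-methoxyphenyl]-1-[4-(benzyloxy)phenyl]propyl}-2,4-dihydroxyphenyl)propan-1-one
Conditions: 1 M aq. HCl, THF, rt
Reagents that add atoms: water, O
Why: Mild aqueous acid hydrolysis of the aryl dioxolane is fast because the oxocarbenium ion is stabilised by the 4-alkoxyphenyl ring, and the benzyl ethers are stable to it.

Step 18
Reactants: 26 the tris(benzyl ether) ketone
Product: 27 3-{2,4-dihydroxy-5-[(1R)-3-(4-hydroxy-2-methoxyphenyl)-1-(4-hydroxyphenyl)propyl]phenyl}-1-(4-hydroxyphenyl)propan-1-one (CNP0253987.1)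
Conditions: H2 (1 atm), 10% Pd/C, EtOAc, rt, stopped at full debenzylation
Reagents that add atoms: none
Why: Catalytic hydrogenolysis cleaves the three aryl benzyl ethers under neutral conditions, while the 4-hydroxyphenyl ketone is deactivated towards reduction and C* is not affected.

**Compound list**

1 | 4-bromo-3-methoxyphenol | COc1cc(O)ccc1Br | starting material
2 | 4-(benzyloxy)-1-bromo-2-methoxybenzene | COc1cc(OCc2ccccc2)ccc1Br | intermediate
3 | but-3-en-1-ylzinc bromide | C=CCC[Zn]Br | starting material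
4 | 4-(benzyloxy)-1-(but-3-en-1-yl)-2-methoxybenzene | COc1cc(OCc2ccccc2)ccc1CCC=C | intermediate
5 | ethyl acrylate | C=CC(=O)OCC | starting material
6 | ethyl (E)-5-[4-(benzyloxy)-2-methoxyphenyl]pent-2-enoate | CCOC(=O)/C=C/CCc1ccc(OCc2ccccc2)cc1OC | intermediate
7 | 4-(benzyloxy)phenylboronic acid | OB(O)c1ccc(OCc2ccccc2)cc1 | starting material
8 | ethyl (S)-5-[4-(benzyloxy)-2-methoxyphenyl]-3-[4-(benzyloxy)phenyl]pentanoate | COc1cc(OCc2ccccc2)ccc1CC[C@H](c1ccc(OCc2ccccc2)cc1)CC(=O)OCC | intermediate
9 | (S)-5-[4-(benzyloxy)-2-methoxyphenyl]-3-[4-(benzyloxy)phenyl]pentanal | COc1cc(OCc2ccccc2)ccc1CC[C@H](c1ccc(OCc2ccccc2)cc1)CC=O | intermediate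
10 | 2-{(1R)-3-[4-(benzyloxy)-2-methoxyphenyl]-1-[4-(benzyloxy)phenyl]propyl}prop-2-enal | COc1cc(OCc2ccccc2)ccc1CC[C@H](c1ccc(OCc2ccccc2)cc1)C(=C)C=O | intermediate
11 | 3-{(1R)-3-[4-(benzyloxy)-2-methoxyphenyl]-1-[4-(benzyloxy)phenyl]propyl}but-3-en-2-ol (carbinol epimers) | COc1cc(OCc2ccccc2)ccc1CC[C@H](c1ccc(OCc2ccccc2)cc1)C(=C)C(C)O | intermediate
12 | 3-{(1R)-3-[4-(benzyloxy)-2-methoxyphenyl]-1-[4-(benzyloxy)phenyl]propyl}but-3-en-2-one | COc1cc(OCc2ccccc2)ccc1CC[C@H](c1ccc(OCc2ccccc2)cc1)C(=C)C(C)=O | intermediate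
13 | 3-chloro-1-(4-hydroxyphenyl)propan-1-one | O=C(CCCl)c1ccc(O)cc1 | starting material
14 | 1-[4-(benzyloxy)phenyl]-3-chloropropan-1-one | O=C(CCCl)c1ccc(OCc2ccccc2)cc1 | intermediate
15 | 2-[4-(benzyloxy)phenyl]-2-(2-chloroethyl)-1,3-dioxolane | ClCCC1(c2ccc(OCc3ccccc3)cc2)OCCO1 | intermediate
16 | 2-[4-(benzyloxy)phenyl]-2-(2-iodoethyl)-1,3-dioxolane | ICCC1(c2ccc(OCc3ccccc3)cc2)OCCO1 | intermediate
17 | ethyl (E)-but-2-enoate (ethyl crotonate) | CCOC(=O)/C=C/C | starting material
18 | lithium dienolate of ethyl crotonate (lithium 1-ethoxybuta-1,3-dien-1-olate), not isolated | CCOC(O[Li])=CC=C | intermediate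
19 | ethyl 2-{2-[2-(4-(benzyloxy)phenyl)-1,3-dioxolan-2-yl]ethyl}but-3-enoate (racemic) | CCOC(=O)C(C=C)CCC1(c2ccc(OCc3ccccc3)cc2)OCCO1 | intermediate
20 | 2-{2-[2-(4-(benzyloxy)phenyl)-1,3-dioxolan-2-yl]ethyl}but-3-enal (racemic) | O=CC(C=C)CCC1(c2ccc(OCc3ccccc3)cc2)OCCO1 | intermediate
21 | lithium enolate of enone 12 (lithium 3-{(1R)-1,3-diarylpropyl}buta-1,3-dien-2-olate), not isolated | COc1cc(OCc2ccccc2)ccc1CC[C@H](c1ccc(OCc2ccccc2)cc1)C(=C)C(=C)O[Li] | intermediate
22 | 2-{(1R)-3-[4-(benzyloxy)-2-methoxyphenyl]-1-[4-(benzyloxy)phenyl]propyl}-6-{2-[2-(4-(benzyloxy)phenyl)-1,3-dioxolan-2-yl]ethyl}-5-hydroxyocta-1,7-dien-3-one (mixture at C5 and C6) | COc1cc(OCc2ccccc2)ccc1CC[C@H](c1ccc(OCc2ccccc2)cc1)C(=C)C(=O)CC(O)C(C=C)CCC1(c2ccc(OCc3ccccc3)cc2)OCCO1 | intermediate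
23 | 2-{(1R)-3-[4-(benzyloxy)-2-methoxyphenyl]-1-[4-(benzyloxy)phenyl]propyl}-6-{2-[2-(4-(benzyloxy)phenyl)-1,3-dioxolan-2-yl]ethyl}octa-1,7-diene-3,5-dione (C6 epimers) | COc1cc(OCc2ccccc2)ccc1CC[C@H](c1ccc(OCc2ccccc2)cc1)C(=C)C(=O)CC(=O)C(C=C)CCC1(c2ccc(OCc3ccccc3)cc2)OCCO1 | intermediate
24 | 4-{(1R)-3-[4-(benzyloxy)-2-methoxyphenyl]-1-[4-(benzyloxy)phenyl]propyl}-6-{2-[2-(4-(benzyloxy)phenyl)-1,3-dioxolan-2-yl]ethyl}cyclohex-4-ene-1,3-dione, not isolated | COc1cc(OCc2ccccc2)ccc1CC[C@H](c1ccc(OCc2ccccc2)cc1)C1=CC(CCC2(c3ccc(OCc4ccccc4)cc3)OCCO2)C(=O)CC1=O | intermediate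
25 | 4-{(1R)-3-[4-(benzyloxy)-2-methoxyphenyl]-1-[4-(benzyloxy)phenyl]propyl}-6-{2-[2-(4-(benzyloxy)phenyl)-1,3-dioxolan-2-yl]ethyl}benzene-1,3-diol | COc1cc(OCc2ccccc2)ccc1CC[C@H](c1ccc(OCc2ccccc2)cc1)c1cc(CCC2(c3ccc(OCc4ccccc4)cc3)OCCO2)c(O)cc1O | intermediate
26 | 1-[4-(benzyloxy)phenyl]-3-(5-{(1R)-3-[4-(benzyloxy)-2-methoxyphenyl]-1-[4-(benzyloxy)phenyl]propyl}-2,4-dihydroxyphenyl)propan-1-one | COc1cc(OCc2ccccc2)ccc1CC[C@H](c1ccc(OCc2ccccc2)cc1)c1cc(CCC(=O)c2ccc(OCc3ccccc3)cc2)c(O)cc1O | intermediate
27 | 3-{2,4-dihydroxy-5-[(1R)-3-(4-hydroxy-2-methoxyphenyl)-1-(4-hydroxyphenyl)propyl]phenyl}-1-(4-hydroxyphenyl)propan-1-one | COc1cc(O)ccc1CC[C@H](c1ccc(O)cc1)c1cc(CCC(=O)c2ccc(O)cc2)c(O)cc1O | target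

**Totals**

Total step count: 18. Longest linear sequence: 13 steps (steps 1–8, then 14–18).

**Steps most likely to fail**

Step 16 (ring-closing metathesis and aromatisation). The catalyst may be held by the chelating β-diketone enol, or the closure may be starved because only the minor diketo tautomer can fold. The vinyl double bond may also migrate into conjugation with the C4 ketone before closure, or the vinyl groups may dimerise. The fallback, which uses known chemistry, sets out from aldol adduct 22, where no enol geometry or chelation is in play and the vinyl group cannot conjugate. Ring-closing metathesis of 22 with the same catalyst in toluene should give 5-hydroxy-2-{(1R)-1,3-diarylpropyl}-4-{2-(2-aryl-1,3-dioxolan-2-yl)ethyl}cyclohex-2-en-1-one F1, an ordinary cyclohexenone closure. Dess–Martin oxidation of F1 (buffered, 0 °C) then gives dione 24, which tautomerises as before, so the route is rejoined at 25.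

Step 14 (aldol addition). The enolate may take the acidic α-proton of the α-vinyl aldehyde, which moves the double bond into conjugation, or it may add in Michael fashion to unreacted enone. The fallback replaces aldol and oxidation by a direct C-acylation under soft enolisation and sets out from ester 19. Saponification (LiOH, THF/H2O, 0 °C) gives 2-{2-[2-(4-(benzyloxy)phenyl)-1,3-dioxolan-2-yl]ethyl}but-3-enoic acid F2. Coupling with 1H-benzotriazole and N,N'-dicyclohexylcarbodiimide in CH2Cl2 gives the N-acylbenzotriazole F3. Ketone 12 is then acylated with F3 in the presence of MgBr2·OEt2 and i-Pr2NEt in CH2Cl2 at rt, which gives dione 23 directly, so the route is rejoined at 23 without passing through 20 or 22.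

Step 13 (partial reduction). The reduction may run on to the primary alcohol, and the β,γ-unsaturated aldehyde may isomerise during work-up. The fallback sets out from ester 19 and goes through the alcohol on purpose. LiAlH4 in THF at 0 °C gives 2-{2-[2-(4-(benzyloxy)phenyl)-1,3-dioxolan-2-yl]ethyl}but-3-en-1-ol F4, which can be purified and stored. Oxidation of F4 with Dess–Martin periodinane and pyridine in CH2Cl2 immediately before the aldol step gives aldehyde 20 under non-aqueous, non-basic conditions, so the route is rejoined at 20.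

**Further compounds**

F1 | step 16 | 5-hydroxy-2-{(1R)-3-[4-(benzyloxy)-2-methoxyphenyl]-1-[4-(benzyloxy)phenyl]propyl}-4-{2-[2-(4-(benzyloxy)phenyl)-1,3-dioxolan-2-yl]ethyl}cyclohex-2-en-1-one (mixture at C4 and C5) | COc1cc(OCc2ccccc2)ccc1CC[C@H](c1ccc(OCc2ccccc2)cc1)C1=CC(CCC2(c3ccc(OCc4ccccc4)cc3)OCCO2)C(O)CC1=O
F2 | step 14 | 2-{2-[2-(4-(benzyloxy)phenyl)-1,3-dioxolan-2-yl]ethyl}but-3-enoic acid (racemic) | OC(=O)C(C=C)CCC1(c2ccc(OCc3ccccc3)cc2)OCCO1
F3 | step 14 | 1-(1H-benzotriazol-1-yl)-2-{2-[2-(4-(benzyloxy)phenyl)-1,3-dioxolan-2-yl]ethyl}but-3-en-1-one (racemic) | C=CC(CCC1(c2ccc(OCc3ccccc3)cc2)OCCO1)C(=O)n1nnc2ccccc21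
F4 | step 13 | 2-{2-[2-(4-(benzyloxy)phenyl)-1,3-dioxolan-2-yl]ethyl}but-3-en-1-ol (racemic) | OCC(C=C)CCC1(c2ccc(OCc3ccccc3)cc2)OCCO1
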